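Ring A of the flavonol is a fully substituted benzene in which the O1–C8a and C4–C4a bonds sit side by side between the oxygen-bearing carbons C8 and C5. Both bonds are therefore cut at once, back to a mirror-symmetric 3,4,5,6-tetramethoxybenzyne and benzyloxyacetic acid. Fluoride-triggered insertion of the aryne into the acyl C–O bond of the acid installs the phenolic oxygen and the C3-oxygenated acyl chain in one operation, with no regiochemical question. The aryne precursor is the ortho-silyl aryl triflate of 2,3,4,5-tetramethoxyphenol. Aroylation, Baker–Venkataraman shift and cyclodehydration then build ring C, and BCl3 finally frees O3, O4' and, by chelation to the C4 carbonyl, O5.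

Key step: step 7

Remark: the target has no stereocentre; diketone 19 is drawn as its diketo tautomer, and its C2 centre is racemic, labile and lost in step 11.

Step 1
Reactants: 1 2,3,4-trimethoxybenzaldehyde
Product: 3 2,3,4-trimethoxyphenol, via 2,3,4-trimethoxyphenyl formate 2 (not isolated)
Conditions: H2O2 (30% aq), cat. H2SO4, MeOH, rt
Reagents that add atoms: hydrogen peroxide, OO
Why: Acid-catalysed Dakin oxidation, in which the hydroperoxide adduct of the electron-rich aldehyde rearranges with aryl migration to formate 2, which is methanolysed in the flask.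

Step 2
Reactants: 3 2,3,4-trimethoxyphenol
Product: 4 1,2,3,4-tetramethoxybenzene
Conditions: MeI, K2CO3, acetone, reflux
Reagents that add atoms: iodomethane, CI
Why: Williamson O-methylation of the phenoxide, with no competing site in the molecule.

Step 3
Reactants: 4 1,2,3,4-tetramethoxybenzene
Product: 7 2,3,4,5-tetramethoxyphenol, via aryllithium 5 (not isolated), via dimethyl arylboronate 6 (not isolated)
Conditions: n-BuLi, TMEDA, THF, 0 °C → rt; B(OMe)3, −78 °C → rt; AcOH, H2O2 (30% aq), 0 °C → rt
Reagents that add atoms: hydrogen peroxide, OO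
Why: Directed ortho-metalation next to a methoxy group (the two free ring positions are equivalent), boration and oxidative carbon-to-oxygen migration from boron should give the phenol in one flask.

Step 4
Reactants: 7 2,3,4,5-tetramethoxyphenol
Product: 8 6-bromo-2,3,4,5-tetramethoxyphenol
Conditions: NBS (1.0 equiv), CH2Cl2, −78 → 0 °C, dark
Reagents that add atoms: N-bromosuccinimide, O=C1CCC(=O)N1Br
Why: Electrophilic aromatic bromination at the only unsubstituted ring carbon, which is ortho to the hydroxyl group, with low temperature and anhydrous medium holding back oxidation of the ring.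

Step 5
Reactants: 8 6-bromo-2,3,4,5-tetramethoxyphenol
Product: 9 (2-bromo-3,4,5,6-tetramethoxyphenoxy)trimethylsilane
Conditions: HMDS, THF, reflux; volatiles removed in vacuo, used crude
Reagents that add atoms: hexamethyldisilazane, C[Si](C)(C)N[Si](C)(C)C
Why: O-Silylation of the phenol by HMDS, driven by loss of ammonia and leaving no salt that would interfere with the lithiation to follow.

Step 6
Reactants: 9 (2-bromo-3,4,5,6-tetramethoxyphenoxy)trimethylsilane
Product: 12 2,3,4,5-tetramethoxy-6-(trimethylsilyl)phenyl trifluoromethanesulfonate, via aryllithium 10 (not isolated), via lithium silylphenoxide 11 (not isolated)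
Conditions: n-BuLi, THF, −100 → −80 °C; Tf2O, −100 → −78 °C
Reagents that add atoms: trifluoromethanesulfonic anhydride, O=S(=O)(OS(=O)(=O)C(F)(F)F)C(F)(F)F
Why: Bromine–lithium exchange followed by 1,3 oxygen-to-carbon silyl shift (retro-Brook rearrangement) gives the ortho-silyl phenoxide, which Tf2O sulfonylates on oxygen, the standard entry to ortho-silyl aryl triflates and proven for phenoxides flanked by a methoxy group.

Step 7
Reactants: 12 2,3,4,5-tetramethoxy-6-(trimethylsilyl)phenyl trifluoromethanesulfonate; 13 benzyloxyacetic acid
Product: 15 2-(benzyloxy)-1-(2-hydroxy-3,4,5,6-tetramethoxyphenyl)ethan-1-one, via 3,4,5,6-tetramethoxybenzyne 14 (not isolated)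
Conditions: 13 (1.2 equiv), CsF (4 equiv), THF, 125 °C, sealed tube
Reagents that add atoms: none
Why: Fluoride removes the silyl group and triflate leaves to give benzyne 14; cesium benzyloxyacetate adds through oxygen, and the aryl anion so formed attacks the ester carbonyl next to it, giving a four-membered alkoxide that opens to the ketone phenoxide, a net insertion of the aryne into the acyl C–O bond that makes C8a–O1 and C4a–C4. This is the known fluoride-induced insertion of arynes into carboxylic acids to give ortho-hydroxyaryl ketones. No ring is closed in the product and no stereocentre is formed. Regioselectivity is not at issue, because both aryne carbons are flanked by methoxy groups and are exchanged by the mirror plane of 14. The chemoselectivity needed, acyl shift before protonation of the aryl anion, is served by hot aprotic THF without water or alcohol: the sparingly soluble CsF first turns the acid into its carboxylate and then releases the aryne slowly, which should also keep the product phenoxide from capturing a second aryne.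

Step 8
Reactants: 16 4-(benzyloxy)benzoic acid
Product: 17 4-(benzyloxy)benzoyl chloride
Conditions: (COCl)2, cat. DMF, CH2Cl2, 0 °C → rt; evaporated, used crude
Reagents that add atoms: oxalyl chloride, O=C(Cl)C(=O)Cl
Why: Acid chloride formation through the chloroiminium species from DMF and oxalyl chloride, mild enough to leave the aryl benzyl ether untouched.

Step 9
Reactants: 15 2-(benzyloxy)-1-(2-hydroxy-3,4,5,6-tetramethoxyphenyl)ethan-1-one; 17 4-(benzyloxy)benzoyl chloride
Product: 18 2-[2-(benzyloxy)acetyl]-3,4,5,6-tetramethoxyphenyl 4-(benzyloxy)benzoate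
Conditions: pyridine, cat. DMAP, CH2Cl2, 0 °C → rt
Reagents that add atoms: none
Why: DMAP-catalysed O-acylation of the phenol by the aroyl chloride, the classical ester formation used for hydrogen-bonded ortho-hydroxyaryl ketones of polymethoxyflavone precursors.

Step 10
Reactants: 18 2-[2-(benzyloxy)acetyl]-3,4,5,6-tetramethoxyphenyl 4-(benzyloxy)benzoate
Product: 19 2-(benzyloxy)-1-[4-(benzyloxy)phenyl]-3-(2-hydroxy-3,4,5,6-tetramethoxyphenyl)propane-1,3-dione
Conditions: LiN(SiMe3)2 (3 equiv), THF, −78 → 0 °C; AcOH quench
Reagents that add atoms: none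
Why: Baker–Venkataraman rearrangement, in which the ketone enolate attacks the neighbouring aryl ester through a six-membered transition state and the aroyl group moves from oxygen to carbon; the new C2 centre forms as a racemate and is removed in the next step.

Step 11
Reactants: 19 2-(benzyloxy)-1-[4-(benzyloxy)phenyl]-3-(2-hydroxy-3,4,5,6-tetramethoxyphenyl)propane-1,3-dione
Product: 20 3-(benzyloxy)-2-[4-(benzyloxy)phenyl]-5,6,7,8-tetramethoxy-4H-chromen-4-one
Conditions: cat. p-TsOH·H2O, toluene, reflux (Dean–Stark)
Reagents that add atoms: none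
Why: Acid-catalysed cyclodehydration, in which the phenol adds to the aroyl carbonyl (6-exo-trig hemiketal formation) and loss of water gives the aromatic chromen-4-one of ring C.

Step 12
Reactants: 20 3-(benzyloxy)-2-[4-(benzyloxy)phenyl]-5,6,7,8-tetramethoxy-4H-chromen-4-one
Product: 21 3,5,4'-trihydroxy-6,7,8-trimethoxyflavone
Conditions: BCl3 (excess), pentamethylbenzene, CH2Cl2, −78 → 0 °C; MeOH, aq. HCl
Reagents that add atoms: none
Why: Lewis-acid ether cleavage with BCl3, in which both benzyl ethers are cleaved with capture of the benzyl cation by pentamethylbenzene and the 5-O-methyl group is removed selectively through a six-membered boron chelate with the C4 carbonyl, while the methoxy groups at C6, C7 and C8 cannot chelate and should stay.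

Compound list
1 | 2,3,4-trimethoxybenzaldehyde | COc1ccc(C=O)c(OC)c1OC | starting material
2 | 2,3,4-trimethoxyphenyl formate | COc1ccc(OC=O)c(OC)c1OC | intermediate (not isolated)
3 | 2,3,4-trimethoxyphenol | COc1ccc(O)c(OC)c1OC | intermediate
4 | 1,2,3,4-tetramethoxybenzene | COc1ccc(OC)c(OC)c1OC | intermediate
5 | (2,3,4,5-tetramethoxyphenyl)lithium | [Li]c1cc(OC)c(OC)c(OC)c1OC | intermediate (not isolated)
6 | dimethyl (2,3,4,5-tetramethoxyphenyl)boronate, released from its lithium trimethoxyborate by AcOH | COB(OC)c1cc(OC)c(OC)c(OC)c1OC | intermediate (not isolated)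
7 | 2,3,4,5-tetramethoxyphenol | COc1cc(O)c(OC)c(OC)c1OC | intermediate
8 | 6-bromo-2,3,4,5-tetramethoxyphenol | COc1c(Br)c(O)c(OC)c(OC)c1OC | intermediate
9 | (2-bromo-3,4,5,6-tetramethoxyphenoxy)trimethylsilane | COc1c(Br)c(O[Si](C)(C)C)c(OC)c(OC)c1OC | intermediate
10 | [2,3,4,5-tetramethoxy-6-(trimethylsilyloxy)phenyl]lithium | COc1c([Li])c(O[Si](C)(C)C)c(OC)c(OC)c1OC | intermediate (not isolated)
11 | lithium 2,3,4,5-tetramethoxy-6-(trimethylsilyl)phenoxide | [Li+].COc1c([Si](C)(C)C)c([O-])c(OC)c(OC)c1OC | intermediate (not isolated)
12 | 2,3,4,5-tetramethoxy-6-(trimethylsilyl)phenyl trifluoromethanesulfonate | COc1c(OC)c(OC)c([Si](C)(C)C)c(OS(=O)(=O)C(F)(F)F)c1OC | intermediate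
13 | benzyloxyacetic acid | OC(=O)COCc1ccccc1 | starting material
14 | 3,4,5,6-tetramethoxybenzyne (1,2-didehydro-3,4,5,6-tetramethoxybenzene) | COC1=C(OC)C(OC)=C(OC)C#C1 | intermediate (not isolated)
15 | 2-(benzyloxy)-1-(2-hydroxy-3,4,5,6-tetramethoxyphenyl)ethan-1-one | COc1c(OC)c(OC)c(C(=O)COCc2ccccc2)c(O)c1OC | intermediate
16 | 4-(benzyloxy)benzoic acid | OC(=O)c1ccc(OCc2ccccc2)cc1 | starting material
17 | 4-(benzyloxy)benzoyl chloride | ClC(=O)c1ccc(OCc2ccccc2)cc1 | intermediate
18 | 2-[2-(benzyloxy)acetyl]-3,4,5,6-tetramethoxyphenyl 4-(benzyloxy)benzoate | COc1c(OC)c(OC)c(C(=O)COCc2ccccc2)c(OC(=O)c2ccc(OCc3ccccc3)cc2)c1OC | intermediate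
19 | 2-(benzyloxy)-1-[4-(benzyloxy)phenyl]-3-(2-hydroxy-3,4,5,6-tetramethoxyphenyl)propane-1,3-dione (racemic at C2) | COc1c(OC)c(OC)c(C(=O)C(OCc2ccccc2)C(=O)c2ccc(OCc3ccccc3)cc2)c(O)c1OC | intermediate
20 | 3-(benzyloxy)-2-[4-(benzyloxy)phenyl]-5,6,7,8-tetramethoxy-4H-chromen-4-one | COc1c(OC)c(OC)c2c(=O)c(OCc3ccccc3)c(-c3ccc(OCc4ccccc4)cc3)oc2c1OC | intermediate
21 | 3,5,4'-trihydroxy-6,7,8-trimethoxyflavone | COc1c(OC)c(O)c2c(=O)c(O)c(-c3ccc(O)cc3)oc2c1OC | target

Total step count: 12. Longest linear sequence: 11 steps (steps 1–7 and 9–12 from aldehyde 1); step 8 is a one-step branch.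

Steps most likely to fail

Step 7. The aryl anion formed after carboxylate addition may be protonated (by residual acid, bifluoride or the α-CH2 of its own ester) before the acyl shift, so that the reaction stops at simple O-arylation; the product phenoxide may also capture a second aryne. The fallback sets out from 8 and comes back at 15. Bromophenol 8 is esterified with commercial benzyloxyacetyl chloride (Et3N, cat. DMAP, CH2Cl2) to 2-bromo-3,4,5,6-tetramethoxyphenyl 2-(benzyloxy)acetate F1. Treatment with n-BuLi in THF at −100 °C then effects bromine–lithium exchange, and the ortho-lithiated aryl ester, formed here in a medium free of proton donors, should undergo 1,3 oxygen-to-carbon acyl shift (the known anionic Fries-type rearrangement of ortho-haloaryl esters) to give 15 after acidic work-up.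

Step 12. Ether cleavage may lose its selectivity: the 6-methoxy group may follow the 5-methoxy group if the mixture is warmed too long, demethylation at C5 may stay incomplete at low temperature, or ring B may be benzylated if cation capture is slow. The fallback sets out from 20 and comes back at 21, and separates the two tasks. Hydrogenolysis (H2, palladium on carbon, Pd/C, EtOAc–MeOH, rt) removes both benzyl groups to give 3-hydroxy-2-(4-hydroxyphenyl)-5,6,7,8-tetramethoxy-4H-chromen-4-one F2. The 5-O-methyl group is then cleaved alone with AlCl3 in MeCN, a reagent known to demethylate only the position peri to the carbonyl in polymethoxyflavones.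

Step 4. Oxidation of the very electron-rich phenol to a quinone (oxidative demethylation at the para methoxy group) may compete with ring bromination, and the following two steps depend on the bromide. The fallback sets out from 7 and comes back at 12, bypassing steps 4–6 without any electrophilic halogenation. Phenol 7 is carbamoylated with isopropyl isocyanate (cat. Et3N, CH2Cl2) to 2,3,4,5-tetramethoxyphenyl N-isopropylcarbamate F3. In-situ N-silylation (TBSOTf, TMEDA), carbamate-directed ortho-lithiation (n-BuLi, TMEDA, Et2O, −78 °C) and quenching with TMSCl should give 2,3,4,5-tetramethoxy-6-(trimethylsilyl)phenyl N-isopropylcarbamate F4. Cleavage of the carbamate with Et2NH and DBU in MeCN at 40 °C, followed by PhNTf2 in the same flask, converts the liberated phenoxide into triflate 12.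

Further compounds
F1 | step 7 | 2-bromo-3,4,5,6-tetramethoxyphenyl 2-(benzyloxy)acetate | COc1c(Br)c(OC(=O)COCc2ccccc2)c(OC)c(OC)c1OC
F2 | step 12 | 3-hydroxy-2-(4-hydroxyphenyl)-5,6,7,8-tetramethoxy-4H-chromen-4-one | COc1c(OC)c(OC)c2c(=O)c(O)c(-c3ccc(O)cc3)oc2c1OC
F3 | step 4 | 2,3,4,5-tetramethoxyphenyl N-isopropylcarbamate | COc1cc(OC(=O)NC(C)C)c(OC)c(OC)c1OC
F4 | step 4 | 2,3,4,5-tetramethoxy-6-(trimethylsilyl)phenyl N-isopropylcarbamate | COc1c([Si](C)(C)C)c(OC(=O)NC(C)C)c(OC)c(OC)c1OC
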